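Two questions put these flasks in order: how many lifetimes of Wy fit into the run, and what Lx does after the first addition.

in all of them: temperature 50 °C
- alder: Wy 0.44 M; Lx 0.60 M; run made earlier
- east: Wy 0.80 M; Lx 0.600 M; time 1.5 h
- west: Wy 0.40 M; Lx 2.50 M; time 1.5 h
- south: Wy 0.40 M; Lx 0.600 M; time 1.5 h
- north-west: Wy 0.80 M; Lx 2.50 M; time 1.5 h

- alder (time / min: Xa / %): 4.00: 13.5; 12.0: 27.4; 20.0: 38.5; 30.0: 42.2

(standard deviation of a reading: 1 percentage point)

- a reading or a percentage of Xa counts all its forms, free or not

- the flasks put in order of amount of Xa, in percent of the Wy charged, best first, at 1.5 h (east / west / south / north-west)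
- the amount of Xa, in percent of the Wy charged of the flask you put first, at 1.5 h
- the amount of Xa, in percent of the Wy charged of the flask you put last, at 1.5 h

The first alder reading gives Wy a pseudo-first-order lifetime of 27.6 min at the Lx charge of south and 6.62 min at that of west. Taken at those charged amounts of Lx, as an estimate, the run spans 3.26 lifetimes in south and 13.6 in west, so the first addition has time to advance far in both.

But does Xa survive? With Lx falling as it is used, the same reading puts the Wy reacted in alder at 55.8% after 30.0 min, whereas Xa reads less, 42.2%. This reckoning commits to a loss: a second Lx adding to Xa, a mono adduct, rather than a return to Wy.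

How far Lx can carry Wy is then measured by the Lx charge as a fraction of the Wy charge, the equivalent ratio: 6.25 in west, 3.12 in north-west, 1.50 in south and 0.750 in east. A Wy carried to the bis adduct takes two Lx. West and north-west hold more than that, so their Lx charge is enough to carry every Wy past Xa, and west holds the highest ratio. East holds less than one Lx per Wy, which caps its Xa at 75.0%. South lies nearest to alder, whose ratio is 1.36. This reckoning gives south, east, north-west, west, with the top somewhat above the last alder reading and the low close to 0%.

The forecast differs, putting west > north-west > south > east with 81% and 38%: “so every flask is at equilibrium by 1.5 h”.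

The flasks give south > east > north-west > west, from 50.4% in south to 0% in west.

    Wy + Lx → Xa (k = 0.00140 M⁻¹ s⁻¹, Ea = 70.0 kJ mol⁻¹)
    Wy + Lx → Ux (k = 1.10 × 10⁻⁴ M⁻¹ s⁻¹, Ea = 72.0 kJ mol⁻¹)
    Lx + Xa → Ve (k = 0.00500 M⁻¹ s⁻¹, Ea = 63.0 kJ mol⁻¹)
    Lx + Ux → Ve (k = 1.30 × 10⁻⁴ M⁻¹ s⁻¹, Ea = 86.0 kJ mol⁻¹)
    Gu ⇌ Xa, rate k5*(cs5 - [Xa]) while solid is left; crystals form when [Xa] > cs5 (solubility = 12.0 mM, k = 0.0170 s⁻¹)
    Xa → Xo (k = 2.50 × 10⁻⁴ s⁻¹, Ea = 92.0 kJ mol⁻¹)
    (constants at 50 °C)

West holds 95.5% of its Wy as Ve, the bis adduct, with 2.22% as Ux and 2.27% as Xo; at two Lx per Ve and one per Ux or Xo, the ratio 6.25 leaves 68.7% of the Lx charge, and the flask shows 69%. The south recipe with 1.6 M of Wy has a ratio of 0.375, and there Lx is the limiting reagent, down to 0.00803% of its charge. In that flask Xa, Ux, Xo and twice Ve add up to 37.5% of the Wy charged, with Xa at 27.4%.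

The runs are simulated with made-up constants; scatter was added.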